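**Retrosynthetic overview**

1. Locants follow the acyclic chain, C-1 (free CH2OH) to C-16 (CH2OAc). The oxepane is O–C6–C7–C8–C9–C10–C11, and the lactone O–C(=O) bridges C-7 and C-11.
2. Key disconnection: the O–C11 and C10–C11 bonds form together. C-11, as a copper carbenoid held by the ester on the C-7 oxygen, inserts into the ring O–C10 bond of a six-membered 2-silyloxytetrahydropyran (O, C6–C10) by oxonium ylide formation and [1,2]-shift. This expands the tetrahydropyran to the oxepane, closes the 1,4-dioxan-2-one ring and sets the C-11 quaternary centre.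
3. Enabling feature: C-10 is a carbinol carbon next to C-11, which carries the ring oxygen. One oxidation level higher, C-10 is an acetal carbon bonded to that oxygen and can migrate. The lactone path C11–C(=O)–O–C7–C6–O places the carbenoid carbon 1,5 to the ring oxygen.
4. The acetal comes from an Achmatowicz rearrangement of an (S)-furyl carbinol: C-6 is set by asymmetric transfer hydrogenation, and C-10 and C-7 are relayed from it. The carbinol comes from nerol (C1–C6) and furan (C7–C10); the C12–C16 arm is a Z-iodide (Still–Gennari) joined by acetoacetate alkylation.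
5. Ring order: furan → pyranone → tetrahydropyran acetal → oxepane plus lactone bridge in one step; desilylation last.

Key step: step 19

Remark: TBS = tert-butyldimethylsilyl. The acetal carbon is assumed to migrate in step 19 with retention, as is usual for [1,2]-shifts of tethered oxonium ylides, and the anomeric configuration in step 8 is chosen on that basis.

**Route**

Step 1
Reactants: 1 nerol
Product: 2 neryl TBS ether
Conditions: TBSCl, imidazole, CH2Cl2, 0 °C to rt
Reagents that add atoms: tert-butyldimethylsilyl chloride, C[Si](C)(Cl)C(C)(C)C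
Why: Imidazole-promoted silyl ether formation at the primary allylic alcohol should be clean and leaves the 2Z-alkene untouched.

Step 2
Reactants: 2 neryl TBS ether
Product: 3 rac-6,7-epoxyneryl TBS ether
Conditions: mCPBA (1.0 equiv), NaHCO3, CH2Cl2, −20 °C
Reagents that add atoms: 3-chloroperoxybenzoic acid, OOC(=O)c1cccc(Cl)c1
Why: Prilezhaev epoxidation should prefer the remote, more electron-rich 6,7-alkene over the 2,3-alkene deactivated by the allylic oxygen; the racemic epoxide stereocentre is destroyed in step 3.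

Step 3
Reactants: 3 rac-6,7-epoxyneryl TBS ether
Product: 5 (4Z)-6-(TBSO)-4-methylhex-4-enal, via 6,7-diol 4 (not isolated)
Conditions: H5IO6, THF–H2O, 0 °C
Reagents that add atoms: none
Why: Acid-promoted epoxide hydrolysis (water enters at the tertiary carbon and leaves with acetone) followed in the same flask by periodate glycol cleavage should give the aldehyde with the Z-alkene and silyl ether intact.

Step 4
Reactants: 5 (4Z)-6-(TBSO)-4-methylhex-4-enal; 6 furan
Product: 8 rac-(4Z)-6-(TBSO)-1-(furan-2-yl)-4-methylhex-4-en-1-ol, via 2-furyllithium 7 (not isolated)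
Conditions: 6, n-BuLi, THF, 0 °C; then 5, −78 °C; then H2O
Reagents that add atoms: none
Why: α-Lithiation of furan and 1,2-addition of the aryllithium to the aldehyde should give the furyl carbinol; its configuration is not controlled here because it is reset in steps 5 and 6.

Step 5
Reactants: 8 rac-furyl carbinol
Product: 9 (4Z)-6-(TBSO)-1-(furan-2-yl)-4-methylhex-4-en-1-one
Conditions: activated MnO2, CH2Cl2, rt
Reagents that add atoms: none
Why: Manganese dioxide oxidation is selective for the benzylic-type furyl carbinol and should not touch the isolated alkene or the silyl ether.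

Step 6
Reactants: 9 furyl ketone
Product: 10 (1S,4Z)-6-(TBSO)-1-(furan-2-yl)-4-methylhex-4-en-1-ol
Conditions: RuCl[(S,S)-TsDPEN](p-cymene) (1 mol%), HCO2H/Et3N (5:2), rt
Reagents that add atoms: none
Why: Noyori–Ikariya asymmetric transfer hydrogenation, in which the furan ring takes the aryl position in the CH/π-organised transition state, should deliver hydride with the (S,S)-ligand to give the (S)-carbinol, the only stereocentre set by a chiral catalyst (later C-6).

Step 7
Reactants: 10 (S)-furyl carbinol
Product: 12 (2S)-6-hydroxy-2-[(3Z)-5-(TBSO)-3-methylpent-3-en-1-yl]-2H-pyran-3(6H)-one, via Z-enedione 11 (not isolated)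
Conditions: VO(acac)2 (3 mol%), t-BuOOH, CH2Cl2, 0 °C to rt
Reagents that add atoms: tert-butyl hydroperoxide, CC(C)(C)OO
Why: Achmatowicz rearrangement; the hydroxyl-directed vanadium peroxide should oxidise the furan far faster than the remote trisubstituted alkene, the hydroxy ene-dione closes to the six-membered lactol, and the carbinol centre is carried over unchanged as C-6.

Step 8
Reactants: 12 pyranone lactol
Product: 13 (2S,6S)-6-(TBSO)-2-[(3Z)-5-(TBSO)-3-methylpent-3-en-1-yl]-2H-pyran-3(6H)-one
Conditions: TBSCl, imidazole, CH2Cl2, −20 to 0 °C; chromatography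
Reagents that add atoms: tert-butyldimethylsilyl chloride, C[Si](C)(Cl)C(C)(C)C
Why: Silylation of the mutarotating lactol should give mainly the 2,6-trans anomer, with the silyloxy group axial (anomeric effect) and the side chain equatorial; this fixes the future C-10 relative to C-6, and the minor cis anomer is removed.

Step 9
Reactants: 13 trans-silyl acetal enone
Product: 14 (2S,3R,6S)-6-(TBSO)-3-methyl-2-[(3Z)-5-(TBSO)-3-methylpent-3-en-1-yl]-3,6-dihydro-2H-pyran-3-ol
Conditions: MeLi, THF, −78 °C; then H2O
Reagents that add atoms: methyllithium, [Li]C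
Why: 1,2-Addition of the hard organolithium to the enone should occur on the face anti to the pseudoaxial anomeric silyloxy group, so the methyl enters cis to the side chain and the tertiary hydroxyl (C-7) ends cis to the silyloxy group.

Step 10
Reactants: 14 tertiary allylic alcohol
Product: 15 (2S,3R,6S)-6-(TBSO)-3-methyl-2-[(3Z)-5-(TBSO)-3-methylpent-3-en-1-yl]tetrahydro-2H-pyran-3-ol
Conditions: 2-nitrobenzenesulfonohydrazide, Et3N, CH2Cl2, rt
Reagents that add atoms: none
Why: Diimide reduction transfers hydrogen through a concerted cyclic transition state and should reduce the cis-disubstituted ring alkene much faster than the trisubstituted side-chain alkene, without acid that would ionise the allylic acetal.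

Step 11
Reactants: 15 tetrahydropyranol; 16 2,2,6-trimethyl-4H-1,3-dioxin-4-one
Product: 18 acetoacetate of 15, via acetylketene 17 (not isolated)
Conditions: xylenes, 140 °C
Reagents that add atoms: none
Why: Thermal retro-hetero-Diels–Alder of the dioxinone releases acetylketene, which acylates even hindered tertiary alcohols under neutral conditions, so the silyl acetal should survive.

Step 12
Reactants: 19 3-(TBSO)propanal; 20 methyl 2-[bis(2,2,2-trifluoroethoxy)phosphoryl]propanoate
Product: 21 methyl (2Z)-5-(TBSO)-2-methylpent-2-enoate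
Conditions: KHMDS, 18-crown-6, THF, −78 °C
Reagents that add atoms: none
Why: Still–Gennari olefination with the trifluoroethyl phosphonate and a dissociated potassium counter-ion should give the kinetic Z-trisubstituted enoate (later the 14Z-alkene).

Step 13
Reactants: 21 Z-enoate
Product: 22 (2Z)-5-(TBSO)-2-methylpent-2-en-1-ol
Conditions: DIBAL-H, CH2Cl2, −78 °C; Rochelle salt
Reagents that add atoms: none
Why: 1,2-Reduction of the conjugated ester with DIBAL-H should give the allylic alcohol without changing the alkene geometry.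

Step 14
Reactants: 22 Z-allylic alcohol
Product: 23 (2Z)-5-(TBSO)-2-methylpent-2-en-1-yl acetate
Conditions: Ac2O, pyridine, DMAP (cat.), CH2Cl2, rt
Reagents that add atoms: acetic anhydride, CC(=O)OC(C)=O
Why: DMAP-catalysed acetylation installs the acetate of the target at C-16 at the outset.

Step 15
Reactants: 23 silyl ether acetate
Product: 24 (2Z)-5-hydroxy-2-methylpent-2-en-1-yl acetate
Conditions: HF·pyridine, THF, 0 °C
Reagents that add atoms: none
Why: Fluoride-mediated desilylation under mildly acidic conditions should free the homoallylic alcohol without acetate cleavage or migration.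

Step 16
Reactants: 24 homoallylic alcohol
Product: 25 (2Z)-5-iodo-2-methylpent-2-en-1-yl acetate
Conditions: I2, PPh3, imidazole, CH2Cl2, 0 °C
Reagents that add atoms: iodine, II
Why: Appel-type iodination of the primary alcohol proceeds by SN2 displacement of the alkoxyphosphonium ion and should leave the allylic acetate untouched.

Step 17
Reactants: 18 acetoacetate; 25 Z-iodide
Product: 26 C-alkylated acetoacetate (both C-2 epimers)
Conditions: NaH, DMF, 0 to 45 °C
Reagents that add atoms: none
Why: Acetoacetic ester alkylation (SN2 of the stabilised sodium enolate on the primary iodide) should attach the C12–C16 arm; the new α-stereocentre forms as a mixture and is erased in step 18.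

Step 18
Reactants: 26 α-alkyl acetoacetate
Product: 27 α-diazo ester
Conditions: 4-acetamidobenzenesulfonyl azide, DBU, MeCN, 0 °C to rt
Reagents that add atoms: 4-acetamidobenzenesulfonyl azide, CC(=O)Nc1ccc(cc1)S(=O)(=O)N=[N+]=[N-]
Why: Regitz deacylative diazo transfer: the enolate adds to the sulfonyl azide and the adduct fragments with transfer of the acetyl group to the sulfonamide nitrogen, leaving the α-alkyl-α-diazo ester.

Step 19
Reactants: 27 α-diazo ester
Product: 29 bis-TBS ether of the target, via oxonium ylide 28 (not isolated)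
Conditions: Cu(hfacac)2 (5 mol%), CH2Cl2, reflux, slow addition of 27
Reagents that add atoms: none
Why: The copper carbenoid at the diazo carbon is attacked by a lone pair of the ring oxygen, which sits 1,5 to it through the ester tether, to give bridged oxonium ylide 28; the ring O–C(acetal) bond, weakened by the exocyclic silyloxy oxygen, then breaks and the acetal carbon recombines with the ester α-carbon in a [1,2]-Stevens shift that inserts this carbon into the ring. The closest known reaction type is the metal-catalysed oxonium ylide formation/[1,2]-shift of diazocarbonyl compounds tethered to cyclic acetals, which enlarges the acetal ring by one atom and gives oxygen-bridged bicycles. The 1,4-dioxan-2-one ring closes by carbenoid–ether ylide formation through a six-membered array, and the oxepane arises by one-carbon ring expansion of the tetrahydropyran. The quaternary centre C-11 can form only with the configuration shown, because the lactone bridge is anchored to the C-7 stereocentre and a bicyclo[3.2.2] frame allows no other; C-10 should migrate with retention, since it is delivered to the ylide carbon on the face from which the ring oxygen departs within a tight, tethered pair. The step needs attack at the ring oxygen to outrun 1,2-hydride shift from the adjacent CH2, insertion into the C6–H bond and attack at the exocyclic oxygen; a copper(II) catalyst that favours ylide formation over C–H insertion, the six-membered reach to the ring oxygen (eight-membered to the other) and the bulky silyl group secure this, and the α-oxygen makes the acetal carbon migrate in preference to C-6.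

Step 20
Reactants: 29 bis-TBS ether
Product: 30 target CNP0174851.1
Conditions: HF·pyridine, pyridine, THF, 0 °C to rt
Reagents that add atoms: none
Why: Global fluoride desilylation under buffered acidic conditions should free the C-1 and C-10 hydroxyls while the allylic acetate and the bridged lactone remain intact.

**Compound list**

1 | nerol, (2Z)-3,7-dimethylocta-2,6-dien-1-ol | CC(C)=CCC/C(C)=C\CO | starting material
2 | neryl TBS ether | CC(C)=CCC/C(C)=C\CO[Si](C)(C)C(C)(C)C | intermediate
3 | rac-6,7-epoxyneryl TBS ether | CC1(C)OC1CC/C(C)=C\CO[Si](C)(C)C(C)(C)C | intermediate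
4 | rac-(6Z)-8-(TBSO)-2,6-dimethyloct-6-ene-2,3-diol | CC(C)(O)C(O)CC/C(C)=C\CO[Si](C)(C)C(C)(C)C | intermediate
5 | (4Z)-6-(TBSO)-4-methylhex-4-enal | O=CCC/C(C)=C\CO[Si](C)(C)C(C)(C)C | intermediate
6 | furan | c1ccoc1 | starting material
7 | 2-furyllithium | [Li]c1ccco1 | intermediate
8 | rac-(4Z)-6-(TBSO)-1-(furan-2-yl)-4-methylhex-4-en-1-ol | OC(CC/C(C)=C\CO[Si](C)(C)C(C)(C)C)c1ccco1 | intermediate
9 | (4Z)-6-(TBSO)-1-(furan-2-yl)-4-methylhex-4-en-1-one | O=C(CC/C(C)=C\CO[Si](C)(C)C(C)(C)C)c1ccco1 | intermediate
10 | (1S,4Z)-6-(TBSO)-1-(furan-2-yl)-4-methylhex-4-en-1-ol | O[C@@H](CC/C(C)=C\CO[Si](C)(C)C(C)(C)C)c1ccco1 | intermediate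
11 | (2Z,5S,8Z)-10-(TBSO)-5-hydroxy-8-methyl-4-oxodeca-2,8-dienal | O[C@@H](CC/C(C)=C\CO[Si](C)(C)C(C)(C)C)C(=O)/C=C\C=O | intermediate
12 | (2S)-6-hydroxy-2-[(3Z)-5-(TBSO)-3-methylpent-3-en-1-yl]-2H-pyran-3(6H)-one, both anomers | OC1C=CC(=O)[C@H](CC/C(C)=C\CO[Si](C)(C)C(C)(C)C)O1 | intermediate
13 | (2S,6S)-6-(TBSO)-2-[(3Z)-5-(TBSO)-3-methylpent-3-en-1-yl]-2H-pyran-3(6H)-one, 2,6-trans | C[Si](C)(C(C)(C)C)O[C@H]1C=CC(=O)[C@H](CC/C(C)=C\CO[Si](C)(C)C(C)(C)C)O1 | intermediate
14 | (2S,3R,6S)-6-(TBSO)-3-methyl-2-[(3Z)-5-(TBSO)-3-methylpent-3-en-1-yl]-3,6-dihydro-2H-pyran-3-ol | C[Si](C)(C(C)(C)C)O[C@H]1C=C[C@@](C)(O)[C@H](CC/C(C)=C\CO[Si](C)(C)C(C)(C)C)O1 | intermediate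
15 | (2S,3R,6S)-6-(TBSO)-3-methyl-2-[(3Z)-5-(TBSO)-3-methylpent-3-en-1-yl]tetrahydro-2H-pyran-3-ol | C[Si](C)(C(C)(C)C)O[C@H]1CC[C@@](C)(O)[C@H](CC/C(C)=C\CO[Si](C)(C)C(C)(C)C)O1 | intermediate
16 | 2,2,6-trimethyl-4H-1,3-dioxin-4-one | CC1=CC(=O)OC(C)(C)O1 | starting material
17 | acetylketene | CC(=O)C=C=O | intermediate
18 | (2S,3R,6S)-6-(TBSO)-3-methyl-2-[(3Z)-5-(TBSO)-3-methylpent-3-en-1-yl]tetrahydro-2H-pyran-3-yl 3-oxobutanoate | C[Si](C)(C(C)(C)C)O[C@H]1CC[C@@](C)(OC(=O)CC(C)=O)[C@H](CC/C(C)=C\CO[Si](C)(C)C(C)(C)C)O1 | intermediate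
19 | 3-(TBSO)propanal | O=CCCO[Si](C)(C)C(C)(C)C | starting material
20 | methyl 2-[bis(2,2,2-trifluoroethoxy)phosphoryl]propanoate | COC(=O)C(C)P(=O)(OCC(F)(F)F)OCC(F)(F)F | starting material
21 | methyl (2Z)-5-(TBSO)-2-methylpent-2-enoate | COC(=O)/C(C)=C\CCO[Si](C)(C)C(C)(C)C | intermediate
22 | (2Z)-5-(TBSO)-2-methylpent-2-en-1-ol | OC/C(C)=C\CCO[Si](C)(C)C(C)(C)C | intermediate
23 | (2Z)-5-(TBSO)-2-methylpent-2-en-1-yl acetate | CC(=O)OC/C(C)=C\CCO[Si](C)(C)C(C)(C)C | intermediate
24 | (2Z)-5-hydroxy-2-methylpent-2-en-1-yl acetate | CC(=O)OC/C(C)=C\CCO | intermediate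
25 | (2Z)-5-iodo-2-methylpent-2-en-1-yl acetate | CC(=O)OC/C(C)=C\CCI | intermediate
26 | tetrahydropyranyl ester as in 18 of (5Z)-2-acetyl-7-acetoxy-6-methylhept-5-enoic acid, both C-2 epimers | C[Si](C)(C(C)(C)C)O[C@H]1CC[C@@](C)(OC(=O)C(CC/C=C(C)\COC(C)=O)C(C)=O)[C@H](CC/C(C)=C\CO[Si](C)(C)C(C)(C)C)O1 | intermediate
27 | tetrahydropyranyl ester as in 18 of (5Z)-7-acetoxy-2-diazo-6-methylhept-5-enoic acid | C[Si](C)(C(C)(C)C)O[C@H]1CC[C@@](C)(OC(=O)C(=[N+]=[N-])CC/C=C(C)\COC(C)=O)[C@H](CC/C(C)=C\CO[Si](C)(C)C(C)(C)C)O1 | intermediate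
28 | bridged oxonium ylide: ring oxygen of 27 bonded to the former diazo carbon, which carries the negative charge | C[Si](C)(C(C)(C)C)O[C@H]1CC[C@@]2(C)OC(=O)[C-](CC/C=C(C)\COC(C)=O)[O+]1[C@H]2CC/C(C)=C\CO[Si](C)(C)C(C)(C)C | intermediate
29 | (2Z)-5-[(1R,2S,5R,9S)-2-(TBSO)-9-[(3Z)-5-(TBSO)-3-methylpent-3-en-1-yl]-5-methyl-7-oxo-6,8-dioxabicyclo[3.2.2]nonan-1-yl]-2-methylpent-2-en-1-yl acetate | CC(=O)OC/C(C)=C\CC[C@@]12O[C@@H](CC/C(C)=C\CO[Si](C)(C)C(C)(C)C)[C@@](C)(CC[C@@H]1O[Si](C)(C)C(C)(C)C)OC2=O | intermediate
30 | CNP0174851.1, (2Z)-5-[(1R,2S,5R,9S)-2-hydroxy-9-[(3Z)-5-hydroxy-3-methylpent-3-en-1-yl]-5-methyl-7-oxo-6,8-dioxabicyclo[3.2.2]nonan-1-yl]-2-methylpent-2-en-1-yl acetate | CC(=O)OC/C(C)=C\CC[C@@]12O[C@@H](CC/C(C)=C\CO)[C@@](C)(CC[C@@H]1O)OC2=O | target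

**Step count**

Total: 20 steps. Longest linear sequence: 15 steps (steps 1–11 and 17–20, from nerol); the side-chain branch is steps 12–16.

**Steps most likely to fail**

1. Step 19. The carbenoid may be consumed before it reaches the ring oxygen, either by 1,2-hydride shift from the adjacent CH2 (giving the α,β-unsaturated ester) or by insertion into the C6–H bond. Ylide formation requires the ring-flipped chair with the ester oxygen axial, which makes these competitors more dangerous. Configuration at the migrating carbon may also be partly lost if the pair loosens.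
 Fallback, setting out from 18 and returning at 29: a vinyl carbenoid without an sp3 β-hydrogen is used, and the arm is built afterwards. Diazo transfer to 18 (4-acetamidobenzenesulfonyl azide, Et3N) should give the diazoacetoacetate F1. NaBH4 reduction should give the 2-diazo-3-hydroxybutanoate F2, and POCl3/Et3N dehydration the vinyldiazoacetate F3, which is used at once. Rh2(OAc)4 should take F3 through the vinyl oxonium ylide F4 to the 1-vinyl bicyclic lactone F5 by the same [1,2]-shift. Separately, copper-catalysed anti-carbomagnesiation of propargyl alcohol with MeMgBr and iodination should give (2Z)-3-iodo-2-methylprop-2-en-1-ol F6. Hydroboration of F5 with 9-BBN should give the B-alkyl-9-BBN adduct F7 (not isolated), and Suzuki–Miyaura coupling with F6 (PdCl2(dppf), AsPh3, Cs2CO3, DMF–H2O) the C-16 allylic alcohol F8 with retention of the Z geometry. Acetylation (Ac2O, pyridine) then gives 29.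

2. Step 9. Facial selectivity of the methyl addition to the half-chair enone may be poor, and conjugate addition, enolisation at C-6 or attack at the anomeric silicon may compete.
 Fallback, setting out from 13 and returning at 15: the methyl group is built from a methylene. Conjugate reduction of 13 with [(Ph3P)CuH]6 should give the saturated pyranone F9. Corey–Chaykovsky reaction with dimethylsulfonium methylide, which attacks cyclohexanone-type chairs axially, should give the spiro-epoxide F10 with the epoxide oxygen equatorial. Opening at the CH2 terminus with LiEt3BH then gives 15.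

3. Step 17. SN2 at the homoallylic iodide may be slow on the hindered β-keto ester, with competing E2 elimination to a diene, O-alkylation or double alkylation, all at the cost of the advanced intermediate.
 Fallback, setting out from 15 and 25 and returning at 26: the alkylation is moved to a cheap donor used in excess. tert-Butyl acetoacetate (NaH, THF–DMF) and 25 should give tert-butyl (5Z)-2-acetyl-7-acetoxy-6-methylhept-5-enoate F11. Heating F11 with 15 in xylenes at 140 °C should release the α-alkyl acetylketene F12, which the tertiary alcohol traps to give 26.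

**Further compounds**

F1 | step 19 | tetrahydropyranyl ester as in 18 of 2-diazo-3-oxobutanoic acid | C[Si](C)(C(C)(C)C)O[C@H]1CC[C@@](C)(OC(=O)C(=[N+]=[N-])C(C)=O)[C@H](CC/C(C)=C\CO[Si](C)(C)C(C)(C)C)O1
F2 | step 19 | tetrahydropyranyl ester as in 18 of 2-diazo-3-hydroxybutanoic acid, both carbinol epimers | C[Si](C)(C(C)(C)C)O[C@H]1CC[C@@](C)(OC(=O)C(=[N+]=[N-])C(C)O)[C@H](CC/C(C)=C\CO[Si](C)(C)C(C)(C)C)O1
F3 | step 19 | tetrahydropyranyl ester as in 18 of 2-diazobut-3-enoic acid | C[Si](C)(C(C)(C)C)O[C@H]1CC[C@@](C)(OC(=O)C(=[N+]=[N-])C=C)[C@H](CC/C(C)=C\CO[Si](C)(C)C(C)(C)C)O1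
F4 | step 19 | vinyl-substituted bridged oxonium ylide | C[Si](C)(C(C)(C)C)O[C@H]1CC[C@@]2(C)OC(=O)[C-](C=C)[O+]1[C@H]2CC/C(C)=C\CO[Si](C)(C)C(C)(C)C
F5 | step 19 | 1-vinyl analogue of 29 (vinyl in place of the C12–C16 arm) | C=C[C@@]12O[C@@H](CC/C(C)=C\CO[Si](C)(C)C(C)(C)C)[C@@](C)(CC[C@@H]1O[Si](C)(C)C(C)(C)C)OC2=O
F6 | step 19 | (2Z)-3-iodo-2-methylprop-2-en-1-ol | OC/C(C)=C\I
F7 | step 19 | B-alkyl-9-borabicyclo[3.3.1]nonane from F5 | B1(CC[C@@]23O[C@@H](CC/C(C)=C\CO[Si](C)(C)C(C)(C)C)[C@@](C)(CC[C@@H]2O[Si](C)(C)C(C)(C)C)OC3=O)C2CCCC1CCC2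
F8 | step 19 | C-16 alcohol corresponding to 29 (deacetyl-29) | OC/C(C)=C\CC[C@@]12O[C@@H](CC/C(C)=C\CO[Si](C)(C)C(C)(C)C)[C@@](C)(CC[C@@H]1O[Si](C)(C)C(C)(C)C)OC2=O
F9 | step 9 | (2S,6S)-6-(TBSO)-2-[(3Z)-5-(TBSO)-3-methylpent-3-en-1-yl]dihydro-2H-pyran-3(4H)-one | C[Si](C)(C(C)(C)C)O[C@H]1CCC(=O)[C@H](CC/C(C)=C\CO[Si](C)(C)C(C)(C)C)O1
F10 | step 9 | spiro-epoxide at C-7 with epoxide oxygen cis to the anomeric silyloxy group | C[Si](C)(C(C)(C)C)O[C@H]1CC[C@]2(CO2)[C@H](CC/C(C)=C\CO[Si](C)(C)C(C)(C)C)O1
F11 | step 17 | tert-butyl (5Z)-2-acetyl-7-acetoxy-6-methylhept-5-enoate | CC(=O)C(CC/C=C(C)\COC(C)=O)C(=O)OC(C)(C)C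
F12 | step 17 | (5Z)-2-acetyl-7-acetoxy-6-methylhepta-1,5-dien-1-one (α-alkyl acetylketene) | CC(=O)C(CC/C=C(C)\COC(C)=O)=C=O
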